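## Structural features

The target is a C15 dibromo ether made of two saturated units joined by one C–C bond: a 7-oxabicyclo[2.2.1]heptane (C1–C6, with O7 bridging C1 and C4) and a cyclohexane (ring A, C1'–C6'), linked C4–C1'. The bicycle carries a methyl group on bridgehead C1, a bromine on C2 and ring A on bridgehead C4; its stereocentres are C1 (R), C2 (R) and C4 (S), and the bromine is endo, on the side of the C5–C6 bridge and anti to O7. Ring A has a gem-dimethyl group at C3' and a bromine at C4'; C1' and C4' are both S, which places the two substituents trans and both equatorial. C1' stands directly next to the quaternary stereocentre C4, but the two belong to different rings joined by a rotating bond, so no cyclic transition state relays configuration from one to the other. Both C–Br bonds are secondary and flanked by a fully substituted carbon (C1, C3'), so substitution there is slow and elimination or cationic shifts compete; alkyl bromides do not survive hydride or radical reductions, and ionisation at C2 invites a 1,2-shift towards an oxygen-stabilised cation at C1. The real difficulty is threefold: two fully substituted ether carbons 1,4 across a bridged ring, the correlation of the absolute sense of the bicycle with that of ring A, and the late placement of two hindered bromides. The key step uses the fact that C1–O7–C4, tied back by C5–C6, is a five-membered cyclic carbonyl ylide and C2–C3 a two-carbon dipolarophile, so the whole bicycle derives from an open δ-keto α-diazo ester chain on ring A; the C1 methyl is then a reduced ester and the C2 bromide an inverted exo oxygen.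

## Logic of the disconnections

22 to 21. The bonds C2–Br and C4'–Br are cut and replaced by C–O bonds of opposite configuration. The bromides tolerate the least chemistry, so they arrive last; 21 has no halogen, and both of its oxygens have a natural origin (dipolarophile, ring ketone). The forward step must invert two hindered secondary carbinol carbons by SN2 without letting either ionise.

21 to 17 (through 20, 19 and 18). The two O–Si bonds are restored and the three C–H bonds of the C1 methyl group are traced to the C–O bonds of a bridgehead ester. An acceptor on C1 is what makes the diazo carbon of the key step manageable, and an ester is the acceptor most simply taken down to CH3. The cost is three reductive operations, the last a displacement at a primary carbon flanked by the quaternary, oxygen-bearing C1; the silyl ethers must be inert to all three.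

17 to 13 and 14 (through 16 and 15). C1–C2 and C3–C4 are cut as a [3+2] cycloreversion, and C1–O7 as the reverse of carbonyl-oxygen capture by a carbene. This removes both rings, both fully substituted ether carbons and the three stereocentres of the bicycle, leaving an open chain on ring A and a two-carbon enol ether. The forward reaction must form the ylide before the carbenoid rearranges, add 14 with its oxygen-bearing carbon at C1 and exo, and choose one ylide face relative to C1'.

13 to 10 and 11 (through 12). The C=N2 unit is traced to an acetyl-activated C–H, and the bond between the two chain methylenes is cut as a conjugate addition. One cheap reagent, 11, serves as carbon nucleophile and as the activating group that diazo transfer removes. The bases must be weak enough to leave C1', now α to a ketone, untouched.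

10 to 7 (through 9 and 8). The bond from the ketone carbon to the vinyl group is cut to an N-methoxy-N-methyl amide; then the O–Si and C4'–H bonds are removed to reveal a ring ketone. C4' is thereby created on a simple monocycle, where the chair steers a bulky hydride: C1' substituent equatorial, hydride from the equatorial side, oxygen axial and cis. The amide must survive the hydride and stop vinyl addition at the ketone stage.

7 to 5 (through 6). One C3' methyl group is cut back to the methylene of a cyclopropane fused at C3'–C4', and that to a silyl enol ether. The enol ether double bond marks which α-carbon receives the second methyl group, which enolate alkylation of a 4-substituted cyclohexanone could not guarantee. The demand is ring opening at the C4'–CH2 bond only.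

5 to 2 and 3 (through 4). After exchange of amide for ester, the ring bonds C1'–C2' and C5'–C6' are cut in a retro-Diels–Alder sense. All six ring carbons, the latent ketone, the first methyl group and the C1' stereocentre reduce to two achiral fragments. The cycloaddition must be regioselective (silyloxy para to the ester) and enantioselective under a chiral Lewis acid.

2 to 1. The O–Si bond of the diene is cut to the enone. Only the acetyl methyl group can be enolised, so the demand is merely silylation mild enough not to polymerise the enone.

## Other disconnections considered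

Alternative 1: The cut goes through ring A and removes C4'–Br and C2'–C3', leaving the finished bromo-oxabicycle with an open 6-methylhepta-1,5-dien-2-yl chain at C4 (A2).
- Forward step: a bromonium donor made chiral by a Lewis-base activator would attack the trisubstituted alkene, and the 1,1-disubstituted alkene would close the six-membered ring through C2'. Loss of a proton would give the cyclohexene A1 and its 1',6' double-bond isomer A3, and hydrogenation of both would finish.
- In favour: the neopentyl C4'–Br bond is made directly, and here the alternative is better than the chosen plan, whose last step must force bromide into that position. The bicycle of A2 could be closed by bromoetherification with the endo bromine in place, so neither bromide would need an inversion.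
- Against: asymmetric bromonium cyclisations with a simple alkene terminator are far less dependable than the pericyclic and hydride chemistry used here. Bromonium transfer between alkenes erodes induction, and the cation at C1' is destabilised by the adjacent C–O bridgehead. The hydrogenation must set C1' trans to a remote C4' bromine with little bias while two C–Br bonds are exposed to hydrogenolysis.
- Comparison: structurally the alternative builds ring A last and the chosen plan builds it first; both must correlate two stereo-domains by reagent control and are equals there. Mechanistically it is cationic, hence prone to elimination and rearrangement, against a concerted cycloaddition. It would probably be a few steps shorter, a point for the alternative, but with two steps of uncertain stereocontrol instead of one.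

Alternative 2: The cut removes C4–C5 and C1–C6 and reads the bicycle as the Diels–Alder adduct of the 3-bromo-2-methylfuran A5, already carrying brominated ring A, with the acrylate 3.
- Forward step: a chiral Lewis acid would have to catalyse the cycloaddition to the endo ester A4; the ester carbon must then be excised and C2=C3 saturated.
- In favour: C1 arrives with its methyl group and C2 with its bromine. Saturation of the bromoalkene from the exo face would leave bromine endo without any substitution at C2, which is better than the chosen plan on that point.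
- Against: furan cycloadditions are reversible and slow for a trisubstituted bromofuran, and strong Lewis acids open oxanorbornenes. Neither the position of the ester (C5 or C6) nor endo/exo is secured. The ester is a passenger whose removal by radical decarboxylation would meet two C–Br bonds, and the ring A bromide must be carried through the furan synthesis.
- Comparison: both plans rely on catalyst control of a cycloaddition face relative to ring A, and both carry an ester that must be edited, so they are equal on these points. Both key steps are concerted, but the furan addition is thermodynamically marginal whereas the ylide addition is strongly downhill. No gain in step count is expected.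

Alternative 3: The cut removes C1–C2 and C5–C6 of the carbocycle, which is traced to the 3-silyloxycyclobutanone A7 and 1-(trimethylsilyl)propyne A8.
- Forward step: zerovalent nickel (Ni(cod)2 with a chiral phosphine) would couple ketone and alkyne to an oxanickelacycle; β-carbon elimination would cleave one of the two diastereotopic acyl C–C bonds and reductive elimination would give the cyclohexenone A6.
- In favour: the route is convergent and uses no diazo compound or carbenoid, a point on which it is better for safety and chemoselectivity. The C1 methyl is introduced as such, which is better than the ester detour. Desymmetrisation of a prochiral ring is at least the equal of face selection on a ylide as a way to set C4.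
- Against: A6 is still a monocycle. O7 must be joined to C1, the α-carbon of the enone, which is not a conjugate addition and requires protodesilylation and redox adjustment before C2 can be addressed. β-Oxygen elimination from the nickelacycle and the regiochemistry of alkyne insertion threaten the key step, and a bulky secondary group on the quaternary carbon lies outside the usual substrate range.
- Comparison: the chosen key step closes both rings and sets three stereocentres, the alternative one ring and one stereocentre. More steps would follow the key step (seven to nine estimated against five), and A7 itself needs a ketene [2+2], so the alternative is longer.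

Key step: step 11

Assumption: for the two catalyst-controlled steps (2 and 11) the antipode of the chiral catalyst is taken to be the one whose facial preference matches the structures drawn for 4 and 17; the catalyst names in the Conditions lines stand for that antipode.

## Route

Step 1
Reactants: 1 3-methylbut-3-en-2-one
Product: 2 2-methyl-3-(triisopropylsilyloxy)buta-1,3-diene
Conditions: i-Pr3SiOTf, Et3N, CH2Cl2, 0 °C → rt
Reagents that add atoms: triisopropylsilyl trifluoromethanesulfonate, CC(C)[Si](OS(=O)(=O)C(F)(F)F)(C(C)C)C(C)C
Why: Silyl enol ether formation by soft enolisation; the acetyl methyl group is the only position whose deprotonation gives an enolate, so the cross-conjugated 2-silyloxydiene should form as a single regioisomer.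

Step 2
Reactants: 2 2-methyl-3-(triisopropylsilyloxy)buta-1,3-diene; 3 2,2,2-trifluoroethyl acrylate
Product: 4 2,2,2-trifluoroethyl (1S)-3-methyl-4-(triisopropylsilyloxy)cyclohex-3-ene-1-carboxylate
Conditions: (R)-o-tolyl-oxazaborolidine (from α,α-diphenylprolinol)·HNTf2 (10 mol%), CH2Cl2, −78 → −40 °C
Reagents that add atoms: none
Why: Enantioselective Diels–Alder reaction under a cationic chiral boron Lewis acid; the silyloxy group directs its nucleophilic diene terminus to the acrylate β-carbon (ester para to oxygen, methyl-bearing carbon meta), and the catalyst shields one face of the bound acrylate, which sets C1' (S).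

Step 3
Reactants: 4 2,2,2-trifluoroethyl (1S)-3-methyl-4-(triisopropylsilyloxy)cyclohex-3-ene-1-carboxylate
Product: 5 (1S)-N-methoxy-N,3-dimethyl-4-(triisopropylsilyloxy)cyclohex-3-ene-1-carboxamide
Conditions: MeNH(OMe)·HCl, i-PrMgCl, THF, −20 °C
Reagents that add atoms: N,O-dimethylhydroxylamine hydrochloride, CNOC.Cl
Why: Weinreb amide formation by magnesium amide aminolysis of the activated ester; at low temperature the α-stereocentre should not enolise and the hindered silyl enol ether keeps the ketone masked.

Step 4
Reactants: 5 (1S)-N-methoxy-N,3-dimethyl-4-(triisopropylsilyloxy)cyclohex-3-ene-1-carboxamide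
Product: 6 (3S)-N-methoxy-N,1-dimethyl-6-(triisopropylsilyloxy)bicyclo[4.1.0]heptane-3-carboxamide (mixture of cyclopropane diastereomers)
Conditions: Et2Zn, CH2I2, CH2Cl2, 0 °C → rt
Reagents that add atoms: diiodomethane, ICI
Why: Simmons–Smith cyclopropanation (Furukawa variant) of the only alkene, an electron-rich enol ether; the facial outcome is irrelevant because both new stereocentres are lost in step 5.

Step 5
Reactants: 6 (3S)-N-methoxy-N,1-dimethyl-6-(triisopropylsilyloxy)bicyclo[4.1.0]heptane-3-carboxamide
Product: 7 (1S)-N-methoxy-N,3,3-trimethyl-4-oxocyclohexane-1-carboxamide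
Conditions: aq. HCl, THF, 50 °C
Reagents that add atoms: none
Why: Acid-mediated ring opening of a siloxycyclopropane (Conia-type α-methylation); cleavage of the C(O)–CH2 bond turns the methylene into the second methyl group at C3' and releases the C4' ketone, while C1' is remote from the carbonyl and cannot epimerise.

Step 6
Reactants: 7 (1S)-N-methoxy-N,3,3-trimethyl-4-oxocyclohexane-1-carboxamide
Product: 8 (1S,4R)-4-hydroxy-N-methoxy-N,3,3-trimethylcyclohexane-1-carboxamide
Conditions: LiBH(s-Bu)3 (L-Selectride), THF, −78 °C; H2O
Reagents that add atoms: none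
Why: Ketone reduction with a bulky trialkylborohydride; with the amide equatorial the hydride enters along the equatorial trajectory and should give the axial alcohol cis to the C1' substituent (4'R), the usual outcome for 2,2-dimethylcyclohexanones, and the amide is not reduced at −78 °C.

Step 7
Reactants: 8 (1S,4R)-4-hydroxy-N-methoxy-N,3,3-trimethylcyclohexane-1-carboxamide
Product: 9 (1S,4R)-4-[(tert-butyldimethylsilyl)oxy]-N-methoxy-N,3,3-trimethylcyclohexane-1-carboxamide
Conditions: t-BuMe2SiOTf, 2,6-lutidine, CH2Cl2, −78 → 0 °C
Reagents that add atoms: tert-butyldimethylsilyl trifluoromethanesulfonate, CC(C)(C)[Si](C)(C)OS(=O)(=O)C(F)(F)F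
Why: Silyl ether formation; the silyl triflate is reactive enough for the hindered axial alcohol and no stereocentre is touched.

Step 8
Reactants: 9 (1S,4R)-4-[(tert-butyldimethylsilyl)oxy]-N-methoxy-N,3,3-trimethylcyclohexane-1-carboxamide
Product: 10 1-[(1S,4R)-4-[(tert-butyldimethylsilyl)oxy]-3,3-dimethylcyclohexyl]prop-2-en-1-one
Conditions: CH2=CHMgBr, THF, −20 → 0 °C; inverse quench into cold 1 M HCl
Reagents that add atoms: vinylmagnesium bromide, C=C[Mg]Br
Why: Weinreb ketone synthesis; the magnesium chelate stops at mono-addition, and quenching into cold acid protonates the liberated amine before it can add to the vinyl ketone.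

Step 9
Reactants: 10 1-[(1S,4R)-4-[(tert-butyldimethylsilyl)oxy]-3,3-dimethylcyclohexyl]prop-2-en-1-one; 11 methyl acetoacetate
Product: 12 methyl 2-acetyl-5-[(1S,4R)-4-[(tert-butyldimethylsilyl)oxy]-3,3-dimethylcyclohexyl]-5-oxopentanoate (both C2 epimers)
Conditions: 11 (3 equiv), Et3N (20 mol%), CH2Cl2, rt
Reagents that add atoms: none
Why: Michael addition of a β-keto ester to a vinyl ketone; the weak amine deprotonates only the acetoacetate, so C1' is not epimerised and the 1,5-diketone should not cyclise at room temperature, and the new centre is destroyed in step 10.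

Step 10
Reactants: 12 methyl 2-acetyl-5-[(1S,4R)-4-[(tert-butyldimethylsilyl)oxy]-3,3-dimethylcyclohexyl]-5-oxopentanoate
Product: 13 methyl 5-[(1S,4R)-4-[(tert-butyldimethylsilyl)oxy]-3,3-dimethylcyclohexyl]-2-diazo-5-oxopentanoate
Conditions: 4-AcNHC6H4SO2N3, DBU, MeCN, 0 °C → rt
Reagents that add atoms: 4-acetamidobenzenesulfonyl azide, CC(=O)Nc1ccc(cc1)S(=O)(=O)N=[N+]=[N-]
Why: Regitz deacylative diazo transfer; the enolate of the α-substituted β-keto ester attacks the sulfonyl azide and the adduct fragments with loss of the acetyl group as the N-acetylsulfonamide, giving the α-alkyl α-diazo ester.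

Step 11
Reactants: 13 methyl 5-[(1S,4R)-4-[(tert-butyldimethylsilyl)oxy]-3,3-dimethylcyclohexyl]-2-diazo-5-oxopentanoate; 14 tert-butyldimethyl(vinyloxy)silane
Product: 17 methyl (1R,2S,4S)-2-[(tert-butyldimethylsilyl)oxy]-4-[(1S,4R)-4-[(tert-butyldimethylsilyl)oxy]-3,3-dimethylcyclohexyl]-7-oxabicyclo[2.2.1]heptane-1-carboxylate, via rhodium carbenoid 15 (not isolated), via carbonyl ylide 16 (not isolated)
Conditions: Rh2(PTTL)4 [dirhodium tetrakis(N-phthaloyl-tert-leucinate), 1 mol%, the enantiomer that delivers 17], 14 (5 equiv), toluene, −78 → −40 °C, slow addition of 13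
Reagents that add atoms: none
Why: Divalent rhodium takes up the diazo carbon of 13 and releases N2 to give the electrophilic carbenoid 15 at the future C1; bulky carboxylate ligands and low temperature are the known means of slowing the competing 1,2-hydride shift of α-alkyl carbenoids. The lone pair of the C4 ketone oxygen then attacks the carbenoid carbon through the two-carbon tether, closing the first ring (five-membered, by C1–O7 bond formation) and giving the ester-stabilised carbonyl ylide 16. The ylide adds to 14 in a suprafacial [3+2] cycloaddition that forms C1–C2 and C3–C4 and so closes the second ring, the six-membered carbocycle bridged by O7. The closest known reaction type is the dirhodium-catalysed tandem carbonyl ylide formation and cycloaddition of diazo keto esters, including its enantioselective form with chiral dirhodium carboxylates. Regiochemistry follows ylide polarity: the ylide LUMO is largest at C4, remote from the ester, so the nucleophilic CH2 terminus of 14 bonds there and the oxygen-bearing carbon becomes C2 next to C1. C1 and C4 are set together because the dipolarophile spans one face of the planar ylide; which face is used relative to C1' must be decided by the chiral ligand sphere while rhodium is still associated with the ylide, because C1' itself offers almost no bias. C2 is set by exo approach, with the bulky silyloxy group pointing towards O7 and away from the C5–C6 bridge. The step needs chemoselectivity (ylide formation before hydride shift or cyclopropanation of 14) and regio-, exo- and face selectivity; the short tether, the ylide polarity, the size of the silyl group and the catalyst are the respective securing elements.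

Step 12
Reactants: 17 methyl (1R,2S,4S)-2-[(tert-butyldimethylsilyl)oxy]-4-[(1S,4R)-4-[(tert-butyldimethylsilyl)oxy]-3,3-dimethylcyclohexyl]-7-oxabicyclo[2.2.1]heptane-1-carboxylate
Product: 18 [(1S,2S,4S)-2-[(tert-butyldimethylsilyl)oxy]-4-[(1S,4R)-4-[(tert-butyldimethylsilyl)oxy]-3,3-dimethylcyclohexyl]-7-oxabicyclo[2.2.1]heptan-1-yl]methanol
Conditions: LiAlH4, THF, 0 °C
Reagents that add atoms: none
Why: Ester reduction to the primary alcohol; the silyl ethers and the bridged ether are inert and no stereocentre is involved (the C1 descriptor changes only through priorities).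

Step 13
Reactants: 18 [(1S,2S,4S)-2-[(tert-butyldimethylsilyl)oxy]-4-[(1S,4R)-4-[(tert-butyldimethylsilyl)oxy]-3,3-dimethylcyclohexyl]-7-oxabicyclo[2.2.1]heptan-1-yl]methanol
Product: 19 [(1S,2S,4S)-2-[(tert-butyldimethylsilyl)oxy]-4-[(1S,4R)-4-[(tert-butyldimethylsilyl)oxy]-3,3-dimethylcyclohexyl]-7-oxabicyclo[2.2.1]heptan-1-yl]methyl 4-methylbenzenesulfonate
Conditions: TsCl, Et3N, DMAP (cat.), CH2Cl2, 0 °C → rt
Reagents that add atoms: 4-methylbenzenesulfonyl chloride, Cc1ccc(cc1)S(Cl)(=O)=O
Why: Sulfonate ester formation at the only free hydroxyl group.

Step 14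
Reactants: 19 [(1S,2S,4S)-2-[(tert-butyldimethylsilyl)oxy]-4-[(1S,4R)-4-[(tert-butyldimethylsilyl)oxy]-3,3-dimethylcyclohexyl]-7-oxabicyclo[2.2.1]heptan-1-yl]methyl 4-methylbenzenesulfonate
Product: 20 (1R,2S,4S)-2-[(tert-butyldimethylsilyl)oxy]-4-[(1S,4R)-4-[(tert-butyldimethylsilyl)oxy]-3,3-dimethylcyclohexyl]-1-methyl-7-oxabicyclo[2.2.1]heptane
Conditions: LiBHEt3, THF, 65 °C
Reagents that add atoms: none
Why: SN2 hydride displacement of a primary tosylate by the most nucleophilic simple borohydride, the usual choice for neopentyl-type sulfonates; the reaction occurs at the exocyclic carbon, so C1 is unaffected.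

Step 15
Reactants: 20 (1R,2S,4S)-2-[(tert-butyldimethylsilyl)oxy]-4-[(1S,4R)-4-[(tert-butyldimethylsilyl)oxy]-3,3-dimethylcyclohexyl]-1-methyl-7-oxabicyclo[2.2.1]heptane
Product: 21 (1R,2S,4S)-4-[(1S,4R)-4-hydroxy-3,3-dimethylcyclohexyl]-1-methyl-7-oxabicyclo[2.2.1]heptan-2-ol
Conditions: Bu4NF, THF, 50 °C
Reagents that add atoms: none
Why: Fluoride-mediated desilylation of both ethers, driven by Si–F bond strength; heating compensates for the hindered positions.

Step 16
Reactants: 21 (1R,2S,4S)-4-[(1S,4R)-4-hydroxy-3,3-dimethylcyclohexyl]-1-methyl-7-oxabicyclo[2.2.1]heptan-2-ol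
Product: 22 (1R,2R,4S)-2-bromo-4-[(1S,4S)-4-bromo-3,3-dimethylcyclohexyl]-1-methyl-7-oxabicyclo[2.2.1]heptane
Conditions: CBr4, PPh3, toluene, 0 → 60 °C
Reagents that add atoms: tetrabromomethane, BrC(Br)(Br)Br
Why: Twofold Appel reaction; each alkoxyphosphonium ion should be displaced by bromide with SN2 inversion, turning the axial C4' oxygen into the equatorial bromide (4'S) and the exo C2 oxygen into the endo bromide (2R), and the neutral, weakly ionising medium is chosen to keep cations at C2 and C4' from forming.

## Compound list

1 | 3-methylbut-3-en-2-one | CC(=O)C(C)=C | starting material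
2 | 2-methyl-3-(triisopropylsilyloxy)buta-1,3-diene | C=C(C)C(=C)O[Si](C(C)C)(C(C)C)C(C)C | intermediate
3 | 2,2,2-trifluoroethyl acrylate | C=CC(=O)OCC(F)(F)F | starting material
4 | 2,2,2-trifluoroethyl (1S)-3-methyl-4-(triisopropylsilyloxy)cyclohex-3-ene-1-carboxylate | CC1=C(O[Si](C(C)C)(C(C)C)C(C)C)CC[C@@H](C1)C(=O)OCC(F)(F)F | intermediate
5 | (1S)-N-methoxy-N,3-dimethyl-4-(triisopropylsilyloxy)cyclohex-3-ene-1-carboxamide | CC1=C(O[Si](C(C)C)(C(C)C)C(C)C)CC[C@@H](C1)C(=O)N(C)OC | intermediate
6 | (3S)-N-methoxy-N,1-dimethyl-6-(triisopropylsilyloxy)bicyclo[4.1.0]heptane-3-carboxamide, mixture of cyclopropane diastereomers | CC12C[C@@H](C(=O)N(C)OC)CCC1(O[Si](C(C)C)(C(C)C)C(C)C)C2 | intermediate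
7 | (1S)-N-methoxy-N,3,3-trimethyl-4-oxocyclohexane-1-carboxamide | CC1(C)C[C@@H](C(=O)N(C)OC)CCC1=O | intermediate
8 | (1S,4R)-4-hydroxy-N-methoxy-N,3,3-trimethylcyclohexane-1-carboxamide | CC1(C)C[C@@H](C(=O)N(C)OC)CC[C@H]1O | intermediate
9 | (1S,4R)-4-[(tert-butyldimethylsilyl)oxy]-N-methoxy-N,3,3-trimethylcyclohexane-1-carboxamide | CC1(C)C[C@@H](C(=O)N(C)OC)CC[C@H]1O[Si](C)(C)C(C)(C)C | intermediate
10 | 1-[(1S,4R)-4-[(tert-butyldimethylsilyl)oxy]-3,3-dimethylcyclohexyl]prop-2-en-1-one | CC1(C)C[C@@H](C(=O)C=C)CC[C@H]1O[Si](C)(C)C(C)(C)C | intermediate
11 | methyl acetoacetate | COC(=O)CC(C)=O | starting material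
12 | methyl 2-acetyl-5-[(1S,4R)-4-[(tert-butyldimethylsilyl)oxy]-3,3-dimethylcyclohexyl]-5-oxopentanoate, both C2 epimers | CC1(C)C[C@@H](C(=O)CCC(C(C)=O)C(=O)OC)CC[C@H]1O[Si](C)(C)C(C)(C)C | intermediate
13 | methyl 5-[(1S,4R)-4-[(tert-butyldimethylsilyl)oxy]-3,3-dimethylcyclohexyl]-2-diazo-5-oxopentanoate | CC1(C)C[C@@H](C(=O)CCC(=[N+]=[N-])C(=O)OC)CC[C@H]1O[Si](C)(C)C(C)(C)C | intermediate
14 | tert-butyldimethyl(vinyloxy)silane | C=CO[Si](C)(C)C(C)(C)C | starting material
15 | rhodium carbenoid of 13, carbene carbon = future C1 ([Rh] stands for the Rh2(PTTL)4 unit) | CC1(C)C[C@@H](C(=O)CCC(=[Rh])C(=O)OC)CC[C@H]1O[Si](C)(C)C(C)(C)C | intermediate (not isolated)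
16 | cyclic carbonyl ylide: 2-(methoxycarbonyl)-5-[(1S,4R)-4-[(tert-butyldimethylsilyl)oxy]-3,3-dimethylcyclohexyl]-3,4-dihydro-2H-furan-1-ium-2-ide | CC1(C)C[C@@H](C2=[O+][C-](C(=O)OC)CC2)CC[C@H]1O[Si](C)(C)C(C)(C)C | intermediate (not isolated)
17 | methyl (1R,2S,4S)-2-[(tert-butyldimethylsilyl)oxy]-4-[(1S,4R)-4-[(tert-butyldimethylsilyl)oxy]-3,3-dimethylcyclohexyl]-7-oxabicyclo[2.2.1]heptane-1-carboxylate (2-exo silyl ether) | CC1(C)C[C@@H]([C@@]23CC[C@@](C(=O)OC)(O2)[C@@H](O[Si](C)(C)C(C)(C)C)C3)CC[C@H]1O[Si](C)(C)C(C)(C)C | intermediate
18 | [(1S,2S,4S)-2-[(tert-butyldimethylsilyl)oxy]-4-[(1S,4R)-4-[(tert-butyldimethylsilyl)oxy]-3,3-dimethylcyclohexyl]-7-oxabicyclo[2.2.1]heptan-1-yl]methanol | CC1(C)C[C@@H]([C@@]23CC[C@@](CO)(O2)[C@@H](O[Si](C)(C)C(C)(C)C)C3)CC[C@H]1O[Si](C)(C)C(C)(C)C | intermediate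
19 | [(1S,2S,4S)-2-[(tert-butyldimethylsilyl)oxy]-4-[(1S,4R)-4-[(tert-butyldimethylsilyl)oxy]-3,3-dimethylcyclohexyl]-7-oxabicyclo[2.2.1]heptan-1-yl]methyl 4-methylbenzenesulfonate | CC1(C)C[C@@H]([C@@]23CC[C@@](COS(=O)(=O)c4ccc(C)cc4)(O2)[C@@H](O[Si](C)(C)C(C)(C)C)C3)CC[C@H]1O[Si](C)(C)C(C)(C)C | intermediate
20 | (1R,2S,4S)-2-[(tert-butyldimethylsilyl)oxy]-4-[(1S,4R)-4-[(tert-butyldimethylsilyl)oxy]-3,3-dimethylcyclohexyl]-1-methyl-7-oxabicyclo[2.2.1]heptane | CC1(C)C[C@@H]([C@@]23CC[C@@](C)(O2)[C@@H](O[Si](C)(C)C(C)(C)C)C3)CC[C@H]1O[Si](C)(C)C(C)(C)C | intermediate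
21 | (1R,2S,4S)-4-[(1S,4R)-4-hydroxy-3,3-dimethylcyclohexyl]-1-methyl-7-oxabicyclo[2.2.1]heptan-2-ol | CC1(C)C[C@@H]([C@@]23CC[C@@](C)(O2)[C@@H](O)C3)CC[C@H]1O | intermediate
22 | (1R,2R,4S)-2-bromo-4-[(1S,4S)-4-bromo-3,3-dimethylcyclohexyl]-1-methyl-7-oxabicyclo[2.2.1]heptane | CC1(C)C[C@@H]([C@@]23CC[C@@](C)(O2)[C@H](Br)C3)CC[C@@H]1Br | target

## Step count and least certain steps

Total step count: 16. Longest linear sequence: 16 steps (1 to 22; the route is linear, with 3, 11 and 14 entering as purchased partners).

Step 11 (key step). Several processes can divert it: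
- 1,2-hydride migration in the α-alkyl carbenoid may outrun capture by the ketone oxygen.
- The excess enol ether may be cyclopropanated directly.
- The ylide may collapse by proton transfer from C5.
- Most likely, the catalyst may discriminate the ylide faces poorly, because C1' differentiates them only through a remote gem-dimethyl group.

Fallback (sets out from 9, returns at 22): the dipolar cycloaddition is replaced by a transannular bromoetherification, which builds the same bicycle by ionic chemistry without a carbenoid. Amide 9 and 3-methylbut-3-enylmagnesium bromide would give the 4-methylpent-4-en-1-one F1. Catalytic asymmetric allylboration of this ketone (allyl-B(O-i-Pr)2, a 3,3'-dibromo-1,1'-bi-2-naphthol catalyst, antipode chosen for the 4S carbinol) would give the octa-1,7-dien-4-ol F2. Ring-closing metathesis with second-generation Grubbs catalyst (H2IMes)(PCy3)Cl2Ru=CHPh would close the 4-methylcyclohex-3-en-1-ol F3. N-Bromosuccinimide in CH2Cl2 at 0 °C would then deliver bromine to the trisubstituted alkene, and the tertiary hydroxyl would open the bromonium ion at the methyl-bearing carbon from the opposite side; this fixes C1 and places bromine endo at C2, giving the bromo ether silyl ether F4. Bu4NF would free the ring A alcohol F5, and one Appel reaction at C4' would give 22. Control at C4 is again reagent control, with separation of C4 epimers as the safety net, but the carbenoid and the inversion at C2 are both avoided.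

Step 16. Displacement at C2 from the endo face, next to the quaternary bridgehead and under the C5–C6 bridge, may be too slow. The C2 alkoxyphosphonium ion may then survive to work-up or ionise with a 1,2-shift of C6 towards the oxygen-stabilised C1 cation; at C4', E2 elimination towards C5' competes with substitution.

Fallback (sets out from 21, returns at 22): C2 is set by exo-face addition of hydrogen instead of substitution. With about 1.2 equivalents of CBr4/PPh3 at room temperature only the ring A alcohol should react, giving the ring A bromo alcohol F6. Dess–Martin periodinane would give the bromo ketone F7. KN(SiMe3)2 and N-(5-chloropyridin-2-yl)bis(trifluoromethanesulfonimide) at −78 °C would give the enol triflate F8; enolisation is possible only towards C3, and the low temperature is meant to prevent β-elimination of the oxygen bridge. Exchange of triflate for bromide with LiBr and catalytic [Cp*Ru(MeCN)3]OTf would give the alkenyl bromide F9. Diimide, generated from 2-nitrobenzenesulfonohydrazide and Et3N, would add H2 to the strained double bond from the exo face and leave bromine endo, which is 22.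

Step 14. Hydride may attack sulfur instead of carbon (S–O cleavage back to 18), or displacement at the neopentyl-type, β-oxygenated carbon may stall.

Fallback (sets out from 18, returns at 20): a radical replaces the SN2 step. I2, PPh3 and imidazole in toluene at 80 °C would give the iodomethyl compound F10, and Bu3SnH with AIBN in toluene at 80 °C would reduce it to 20; no bromide is present at this stage.

Step 2. The strongly acidic catalyst may protodesilylate or oligomerise the diene, or the extra methyl group may erode regio- or enantiocontrol.

Fallback (sets out from 2, returns at 5): auxiliary control replaces catalyst control. (R)-3-Acryloyl-4-benzyloxazolidin-2-one with Et2AlCl in CH2Cl2 at −78 °C would give the imide cycloadduct F11; the chelated s-cis acryloyl unit is shielded on one face by the benzyl group, which should lead to 1S. Me3Al and MeNH(OMe)·HCl would then convert F11 directly into 5 with release of the oxazolidinone.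

## Further compounds

F1 | step 11 | 1-[(1S,4R)-4-[(tert-butyldimethylsilyl)oxy]-3,3-dimethylcyclohexyl]-4-methylpent-4-en-1-one | CC1(C)C[C@@H](C(=O)CCC(C)=C)CC[C@H]1O[Si](C)(C)C(C)(C)C
F2 | step 11 | (4S)-4-[(1S,4R)-4-[(tert-butyldimethylsilyl)oxy]-3,3-dimethylcyclohexyl]-7-methylocta-1,7-dien-4-ol | CC1(C)C[C@@H]([C@@](O)(CC=C)CCC(C)=C)CC[C@H]1O[Si](C)(C)C(C)(C)C
F3 | step 11 | (1S)-1-[(1S,4R)-4-[(tert-butyldimethylsilyl)oxy]-3,3-dimethylcyclohexyl]-4-methylcyclohex-3-en-1-ol | CC1(C)C[C@@H]([C@]2(O)CCC(C)=CC2)CC[C@H]1O[Si](C)(C)C(C)(C)C
F4 | step 11 | tert-butyl{[(1R,4S)-4-[(1R,2R,4S)-2-bromo-1-methyl-7-oxabicyclo[2.2.1]heptan-4-yl]-2,2-dimethylcyclohexyl]oxy}dimethylsilane | CC1(C)C[C@@H]([C@@]23CC[C@@](C)(O2)[C@H](Br)C3)CC[C@H]1O[Si](C)(C)C(C)(C)C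
F5 | step 11 | (1R,4S)-4-[(1R,2R,4S)-2-bromo-1-methyl-7-oxabicyclo[2.2.1]heptan-4-yl]-2,2-dimethylcyclohexan-1-ol | CC1(C)C[C@@H]([C@@]23CC[C@@](C)(O2)[C@H](Br)C3)CC[C@H]1O
F6 | step 16 | (1R,2S,4S)-4-[(1S,4S)-4-bromo-3,3-dimethylcyclohexyl]-1-methyl-7-oxabicyclo[2.2.1]heptan-2-ol | CC1(C)C[C@@H]([C@@]23CC[C@@](C)(O2)[C@@H](O)C3)CC[C@@H]1Br
F7 | step 16 | (1R,4S)-4-[(1S,4S)-4-bromo-3,3-dimethylcyclohexyl]-1-methyl-7-oxabicyclo[2.2.1]heptan-2-one | CC1(C)C[C@@H]([C@@]23CC[C@@](C)(O2)C(=O)C3)CC[C@@H]1Br
F8 | step 16 | (1R,4R)-4-[(1S,4S)-4-bromo-3,3-dimethylcyclohexyl]-1-methyl-7-oxabicyclo[2.2.1]hept-2-en-2-yl trifluoromethanesulfonate | CC1(C)C[C@@H]([C@@]23CC[C@@](C)(O2)C(OS(=O)(=O)C(F)(F)F)=C3)CC[C@@H]1Br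
F9 | step 16 | (1R,4R)-2-bromo-4-[(1S,4S)-4-bromo-3,3-dimethylcyclohexyl]-1-methyl-7-oxabicyclo[2.2.1]hept-2-ene | CC1(C)C[C@@H]([C@@]23CC[C@@](C)(O2)C(Br)=C3)CC[C@@H]1Br
F10 | step 14 | (1R,2S,4S)-2-[(tert-butyldimethylsilyl)oxy]-4-[(1S,4R)-4-[(tert-butyldimethylsilyl)oxy]-3,3-dimethylcyclohexyl]-1-(iodomethyl)-7-oxabicyclo[2.2.1]heptane | CC1(C)C[C@@H]([C@@]23CC[C@@](CI)(O2)[C@@H](O[Si](C)(C)C(C)(C)C)C3)CC[C@H]1O[Si](C)(C)C(C)(C)C
F11 | step 2 | (4R)-4-benzyl-3-[(1S)-3-methyl-4-(triisopropylsilyloxy)cyclohex-3-ene-1-carbonyl]-1,3-oxazolidin-2-one | CC1=C(O[Si](C(C)C)(C(C)C)C(C)C)CC[C@@H](C1)C(=O)N2[C@H](Cc3ccccc3)COC2=O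
A1 | alternative 1 | (1R,2R,4S)-2-bromo-4-[(4S)-4-bromo-3,3-dimethylcyclohex-1-en-1-yl]-1-methyl-7-oxabicyclo[2.2.1]heptane | CC1(C)C=C([C@@]23CC[C@@](C)(O2)[C@H](Br)C3)CC[C@@H]1Br
A2 | alternative 1 | (1R,2R,4S)-2-bromo-1-methyl-4-(6-methylhepta-1,5-dien-2-yl)-7-oxabicyclo[2.2.1]heptane | CC(C)=CCCC(=C)[C@@]12CC[C@@](C)(O1)[C@H](Br)C2
A3 | alternative 1 | 1',6'-didehydro isomer of A1: (1R,2R,4S)-2-bromo-4-[(4S)-4-bromo-5,5-dimethylcyclohex-1-en-1-yl]-1-methyl-7-oxabicyclo[2.2.1]heptane | CC1(C)CC([C@@]23CC[C@@](C)(O2)[C@H](Br)C3)=CC[C@@H]1Br
A4 | alternative 2 | 2,2,2-trifluoroethyl endo-6-carboxylate of 2-bromo-4-[(1S,4S)-4-bromo-3,3-dimethylcyclohexyl]-1-methyl-7-oxabicyclo[2.2.1]hept-2-ene | CC1(C)C[C@@H]([C@@]23C[C@H](C(=O)OCC(F)(F)F)[C@@](C)(O2)C(Br)=C3)CC[C@@H]1Br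
A5 | alternative 2 | 3-bromo-5-[(1S,4S)-4-bromo-3,3-dimethylcyclohexyl]-2-methylfuran | CC1(C)C[C@@H](c2cc(Br)c(C)o2)CC[C@@H]1Br
A6 | alternative 3 | 5-[(1S,4R)-4-[(tert-butyldimethylsilyl)oxy]-3,3-dimethylcyclohexyl]-2-methyl-3-(trimethylsilyl)-5-(trimethylsilyloxy)cyclohex-2-en-1-one | CC1(C)C[C@@H]([C@]2(O[Si](C)(C)C)CC([Si](C)(C)C)=C(C)C(=O)C2)CC[C@H]1O[Si](C)(C)C(C)(C)C
A7 | alternative 3 | 3-[(1S,4R)-4-[(tert-butyldimethylsilyl)oxy]-3,3-dimethylcyclohexyl]-3-(trimethylsilyloxy)cyclobutan-1-one | CC1(C)C[C@@H](C2(O[Si](C)(C)C)CC(=O)C2)CC[C@H]1O[Si](C)(C)C(C)(C)C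
A8 | alternative 3 | trimethyl(prop-1-yn-1-yl)silane | CC#C[Si](C)(C)C
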